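Ring C is grown, not coupled. Its contiguous oxygen-bearing carbons C3 to C6 are the four carbons of dimethyl squarate. C1, bearing the ether oxygen to ring B, and the CH at C2 come from a 1-aryloxyvinyl unit already carrying rings A and B. Heating precursor 15, the O-silylated adduct of the two, opens the cyclobutenone and recloses it through a new C2 to C3 bond. This one operation gives the arene with the crowded ether to ring B in place and the para oxygens differentiated (C3 phenol, C6 silyl ether). Arylation at C6 adds ring D, repetition builds ring E, and an FG bromide then BBr3 finish.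

Key step: step 8

Conventions and assumption:
- Rings run from A (2,4,6-trioxygenated end ring) to G (3,4,5-trioxygenated end ring).
- In rings C and E, C1 carries the ether oxygen to the preceding ring, C2 is the only CH, C3 to C5 carry OH (OMe when protected), and C6 carries the ether oxygen to the following ring.
- In rings B, D and F, C1 carries the oxygen to the preceding ring and C4 the oxygen to the following ring.
- The target has no stereocentre and its diaryl ether axes are taken as freely rotating.
- Adducts 15 and 30 are used as racemates, because their single stereocentre is lost on aromatisation.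

Step 1
Reactants: 1 4-bromo-2,6-dimethoxyphenol
Product: 2 2-benzyloxy-5-bromo-1,3-dimethoxybenzene
Conditions: BnBr, K2CO3, DMF, rt
Reagents that add atoms: benzyl bromide, BrCc1ccccc1
Why: Williamson ether synthesis on the phenoxide masks the hydroxyl, so that 2 acts purely as the aryl halide partner in steps 2 and 10 and can be unmasked later without touching methyl or diaryl ethers.

Step 2
Reactants: 2 2-benzyloxy-5-bromo-1,3-dimethoxybenzene; 3 2,4,6-trimethoxyphenol
Product: 4 AB benzyl ether
Conditions: CuI (10 mol %), picolinic acid (20 mol %), K3PO4, DMSO, 90 °C, Ar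
Reagents that add atoms: none
Why: Ullmann-type diaryl ether synthesis with the CuI–picolinic acid system, which tolerates di-ortho-substituted phenols, joins hindered phenol 3 to a bromide whose two ortho positions are free, and exclusion of air protects the electron-rich phenoxide.

Step 3
Reactants: 4 AB benzyl ether
Product: 5 AB phenol
Conditions: H2 (1 atm), 10% Pd/C, EtOAc–MeOH, rt
Reagents that add atoms: none
Why: Catalytic hydrogenolysis cleaves only the benzylic C–O bond, since aryl methyl ethers and diaryl ethers are inert to H2 over Pd/C.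

Step 4
Reactants: 5 AB phenol; 6 trichloroethylene
Product: 7 AB (E)-1,2-dichlorovinyl ether
Conditions: K2CO3, DMF, 70 °C
Reagents that add atoms: none
Why: In this trichloroethylene route to ynol ether precursors the base eliminates HCl to give dichloroacetylene, a slim electrophile that even the flanked phenoxide can reach, and anti addition of ArO–H across it sets the E geometry.

Step 5
Reactants: 7 AB (E)-1,2-dichlorovinyl ether
Product: 10 AB ethynyl ether, via AB chloroethynyl ether 8 (not isolated), via AB lithium acetylide 9 (not isolated)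
Conditions: n-BuLi (3 equiv), THF, −78 → −40 °C; H2O, −78 °C
Reagents that add atoms: none
Why: β-Elimination of HCl by n-BuLi and chlorine–lithium exchange on the chloroalkyne (the standard conversion of dichlorovinyl ethers into ynol ethers) give the acetylide, and the aqueous quench protonates it together with any ring position lithiated by the excess base.

Step 6
Reactants: 10 AB ethynyl ether
Product: 11 AB 1-iodovinyl ether
Conditions: TMSI + MeOH (1.0 equiv each, premixed to give HI), CH2Cl2, −78 °C; cold aq NaHCO3; used at once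
Reagents that add atoms: iodotrimethylsilane (iodine source, as HI), C[Si](C)(C)I
Why: Markovnikov hydroiodination of an ynol ether proceeds by protonation of the terminal carbon to an oxygen-stabilised ketenium ion that iodide captures at the oxygen-bearing carbon, so the regiochemistry is set electronically, and one equivalent of HI at −78 °C guards against a second addition and leaves aryl methyl ethers alone.

Step 7
Reactants: 11 AB 1-iodovinyl ether; 12 dimethyl squarate
Product: 15 racemic AB squarate adduct TBS ether, via AB vinyllithium 13 (not isolated), via AB lithium alkoxide 14 (not isolated)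
Conditions: t-BuLi (2.0 equiv), THF–Et2O, −78 °C; cannulate into 12, THF, −78 °C; 2,6-lutidine, TBSOTf, −78 → −20 °C
Reagents that add atoms: tert-butyldimethylsilyl triflate, CC(C)(C)[Si](C)(C)OS(=O)(=O)C(F)(F)F
Why: Iodine–lithium exchange outruns ring metalation at −78 °C, the alkenyllithium adds 1,2 to one carbonyl of the squarate ester (the standard entry to 4-alkenylcyclobutenones), and trapping the hindered tertiary alkoxide in the flask with the silyl triflate under lutidine buffering avoids the acid-induced loss of methanol that free carbinols of this type suffer; the new carbinol stereocentre forms as a racemate and is erased in step 8.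

Step 8
Reactants: 15 racemic AB squarate adduct TBS ether
Product: 18 ABC trimer C3 phenol C6 silyl ether, via AB dienylketene 16 (not isolated), via ring C dienone 17 (not isolated)
Conditions: degassed toluene (0.02 M), 110 °C, Ar, base-washed glassware
Reagents that add atoms: none
Why: Thermal 4π conrotatory opening of the carbonyl–carbinol bond of the cyclobutenone gives dienylketene 16, 6π disrotatory closure between the ketene carbon and the vinyl CH2 forms the ring C C2–C3 bond (a six-membered carbocycle closed by electrocyclisation), and enolisation of dienone 17 delivers the arene. The closest known reaction type is the Moore ring expansion of 4-alkenyl-4-oxycyclobutenones, made from squarate esters and alkenyllithiums, to hydroquinone derivatives; the aryloxy group on the inner vinyl carbon is a donor substituent that takes no part in bond reorganisation. No stereocentre is formed and the one in 15 disappears. The selectivity needed is torquoselectivity: the silyloxy donor on the breaking carbon rotates outward, which turns the aryloxyvinyl arm inward toward the ketene, and a ketene opened the wrong way can only reclose to 15. Regiochemistry is fixed by connectivity, since the carbonyl carbon becomes C3 (free phenol) and the carbinol carbon becomes C6 (silyl ether), and because these oxygens are para no silyl migration can scramble them. Dilute, degassed and acid-free conditions keep the ketene from dimerising and the electron-rich phenol from oxidising.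

Step 9
Reactants: 18 ABC trimer C3 phenol C6 silyl ether
Product: 20 ABC phenol, via ABC silyl ether 19 (not isolated)
Conditions: MeI, K2CO3, dry acetone, 40 °C; filter, evaporate; TBAF, AcOH (1:1), THF, 0 °C
Reagents that add atoms: iodomethane, CI
Why: Williamson methylation caps the only free phenol while dry carbonate in acetone leaves the doubly flanked aryl silyl ether intact, evaporation removes excess MeI, and fluoride-induced desilylation buffered by acetic acid then frees the C6 hydroxyl without leaving an oxidisable phenoxide.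

Step 10
Reactants: 20 ABC phenol; 2 2-benzyloxy-5-bromo-1,3-dimethoxybenzene
Product: 21 ABCD benzyl ether
Conditions: 2 (1.5 equiv), CuI (20 mol %), picolinic acid (40 mol %), K3PO4, DMSO, 100 °C, Ar
Reagents that add atoms: none
Why: Ullmann-type diaryl ether synthesis as in step 2, in which the hindrance sits only on the phenol while the cheap bromide, used in excess, is open at both ortho positions.

Step 11
Reactants: 21 ABCD benzyl ether
Product: 22 ABCD phenol
Conditions: H2 (1 atm), 10% Pd/C, EtOAc–MeOH, rt
Reagents that add atoms: none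
Why: Catalytic hydrogenolysis of the single benzyl aryl ether, with all methyl and diaryl ethers inert as in step 3.

Step 12
Reactants: 22 ABCD phenol; 6 trichloroethylene
Product: 23 ABCD (E)-1,2-dichlorovinyl ether
Conditions: K2CO3, DMF, 70 °C
Reagents that add atoms: none
Why: Anti addition of the ring D phenoxide to dichloroacetylene formed from trichloroethylene, the same dichlorovinyl ether synthesis as step 4 on an identical 2,6-dimethoxyphenol environment, gives the E alkene.

Step 13
Reactants: 23 ABCD (E)-1,2-dichlorovinyl ether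
Product: 26 ABCD ethynyl ether, via ABCD chloroethynyl ether 24 (not isolated), via ABCD lithium acetylide 25 (not isolated)
Conditions: n-BuLi (3.5 equiv), THF, −78 → −40 °C; H2O, −78 °C
Reagents that add atoms: none
Why: Elimination and chlorine–lithium exchange as in step 5 give the ynol ether, a little more base being allowed for chelation by the many methoxy groups.

Step 14
Reactants: 26 ABCD ethynyl ether
Product: 27 ABCD 1-iodovinyl ether
Conditions: TMSI + MeOH (1.0 equiv each, premixed to give HI), CH2Cl2, −78 °C; cold aq NaHCO3; used at once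
Reagents that add atoms: iodotrimethylsilane (iodine source, as HI), C[Si](C)(C)I
Why: Markovnikov hydroiodination of the ynol ether through the oxygen-stabilised ketenium ion, as in step 6, places iodine on the oxygen-bearing carbon.

Step 15
Reactants: 27 ABCD 1-iodovinyl ether; 12 dimethyl squarate
Product: 30 racemic ABCD squarate adduct TBS ether, via ABCD vinyllithium 28 (not isolated), via ABCD lithium alkoxide 29 (not isolated)
Conditions: t-BuLi (2.0 equiv), THF–Et2O, −78 °C; cannulate into 12, THF, −78 °C; 2,6-lutidine, TBSOTf, −78 → −20 °C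
Reagents that add atoms: tert-butyldimethylsilyl triflate, CC(C)(C)[Si](C)(C)OS(=O)(=O)C(F)(F)F
Why: Iodine–lithium exchange, 1,2-addition of the alkenyllithium to the squarate ester and silylation of the alkoxide in the flask repeat step 7, and the racemic carbinol centre is erased in step 16.

Step 16
Reactants: 30 racemic ABCD squarate adduct TBS ether
Product: 33 ABCDE pentamer C3 phenol C6 silyl ether, via ABCD dienylketene 31 (not isolated), via ring E dienone 32 (not isolated)
Conditions: degassed toluene (0.02 M), 110 °C, Ar, base-washed glassware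
Reagents that add atoms: none
Why: The same Moore-type 4π opening and 6π closure as in step 8, steered by outward rotation of the silyloxy group, forms the ring E C2–C3 bond and ring E with its C3 phenol free and its C6 oxygen silylated.

Step 17
Reactants: 33 ABCDE pentamer C3 phenol C6 silyl ether
Product: 35 ABCDE phenol, via ABCDE silyl ether 34 (not isolated)
Conditions: MeI, K2CO3, dry acetone, 40 °C; filter, evaporate; TBAF, AcOH (1:1), THF, 0 °C
Reagents that add atoms: iodomethane, CI
Why: Williamson methylation of the ring E C3 phenol followed by buffered fluoride desilylation at C6 repeats step 9.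

Step 18
Reactants: 1 4-bromo-2,6-dimethoxyphenol; 36 3,4,5-trimethoxyphenylboronic acid
Product: 37 FG bromide
Conditions: Cu(OAc)2 (2 equiv), pyridine, 4 Å MS, CH2Cl2, air, rt
Reagents that add atoms: none
Why: Chan–Lam O-arylation takes its aryl group from boron at room temperature, accepts di-ortho-substituted phenols and leaves the aryl bromide untouched, so the FG unit is obtained in one operation without protection.

Step 19
Reactants: 35 ABCDE phenol; 37 FG bromide
Product: 38 octadeca-O-methyl heptamer
Conditions: 37 (1.5 equiv), CuI (20 mol %), picolinic acid (40 mol %), K3PO4, DMSO, 100 °C, Ar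
Reagents that add atoms: none
Why: Ullmann-type diaryl ether synthesis of the same hindered-phenol and open-bromide pairing already used in steps 2 and 10 closes the last ether, between ring E C6 and ring F C1.

Step 20
Reactants: 38 octadeca-O-methyl heptamer
Product: 39 CNP0292517.0
Conditions: BBr3 (36 equiv), CH2Cl2, −78 °C → rt, Ar; degassed H2O, 0 °C; Sephadex LH-20 under Ar
Reagents that add atoms: none
Why: Lewis-acid dealkylation of aryl methyl ethers by BBr3 proceeds by bromide attack on the methyl carbon of the boron–ether complex, which cleaves all eighteen O–CH3 bonds but cannot cleave the six diaryl ethers, whose carbons are all sp2.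

Compound list
1 | 4-bromo-2,6-dimethoxyphenol | COc1cc(Br)cc(OC)c1O | starting material
2 | 2-benzyloxy-5-bromo-1,3-dimethoxybenzene (bromide for rings B and D) | COc1cc(Br)cc(OC)c1OCc2ccccc2 | intermediate
3 | 2,4,6-trimethoxyphenol (ring A) | COc1cc(OC)c(O)c(OC)c1 | starting material
4 | AB benzyl ether: 2-benzyloxy-1,3-dimethoxy-5-(2,4,6-trimethoxyphenoxy)benzene | COc1cc(OC)c(Oc2cc(OC)c(OCc3ccccc3)c(OC)c2)c(OC)c1 | intermediate
5 | AB phenol: 2,6-dimethoxy-4-(2,4,6-trimethoxyphenoxy)phenol | COc1cc(OC)c(Oc2cc(OC)c(O)c(OC)c2)c(OC)c1 | intermediate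
6 | trichloroethylene | ClC=C(Cl)Cl | starting material
7 | AB (E)-1,2-dichlorovinyl ether (on the ring B C4 oxygen) | COc1cc(OC)c(Oc2cc(OC)c(O/C(Cl)=C\Cl)c(OC)c2)c(OC)c1 | intermediate
8 | AB chloroethynyl ether | COc1cc(OC)c(Oc2cc(OC)c(OC#CCl)c(OC)c2)c(OC)c1 | intermediate
9 | AB lithium acetylide (lithium aryloxyacetylide) | COc1cc(OC)c(Oc2cc(OC)c(OC#C[Li])c(OC)c2)c(OC)c1 | intermediate
10 | AB ethynyl ether: 2-ethynyloxy-1,3-dimethoxy-5-(2,4,6-trimethoxyphenoxy)benzene | COc1cc(OC)c(Oc2cc(OC)c(OC#C)c(OC)c2)c(OC)c1 | intermediate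
11 | AB 1-iodovinyl ether | COc1cc(OC)c(Oc2cc(OC)c(OC(I)=C)c(OC)c2)c(OC)c1 | intermediate
12 | dimethyl squarate | COC1=C(OC)C(=O)C1=O | starting material
13 | AB vinyllithium (1-aryloxyvinyllithium) | COc1cc(OC)c(Oc2cc(OC)c(OC([Li])=C)c(OC)c2)c(OC)c1 | intermediate
14 | AB lithium alkoxide (racemic 1,2-adduct to the squarate) | COc1cc(OC)c(Oc2cc(OC)c(OC(=C)C3(O[Li])C(OC)=C(OC)C3=O)c(OC)c2)c(OC)c1 | intermediate
15 | racemic 4-[1-(AB-oxy)vinyl]-4-(tert-butyldimethylsilyloxy)-2,3-dimethoxycyclobut-2-en-1-one | C=C(Oc1c(OC)cc(Oc2c(OC)cc(OC)cc2OC)cc1OC)C1(O[Si](C)(C)C(C)(C)C)C(OC)=C(OC)C1=O | intermediate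
16 | AB (Z)-dienylketene (aryloxyvinyl arm cis to the ketene-bearing carbon) | COc1cc(OC)c(Oc2cc(OC)c(OC(=C)/C(O[Si](C)(C)C(C)(C)C)=C(OC)\C(OC)=C=O)c(OC)c2)c(OC)c1 | intermediate
17 | ring C cyclohexa-2,4-dienone (keto tautomer of 18) | COc1cc(OC)c(Oc2cc(OC)c(OC3=C(O[Si](C)(C)C(C)(C)C)C(OC)=C(OC)C(=O)C3)c(OC)c2)c(OC)c1 | intermediate
18 | ABC trimer, ring C C3 phenol, C4 and C5 methoxy, C6 TBS ether | COc1cc(OC)c(Oc2cc(OC)c(Oc3cc(O)c(OC)c(OC)c3O[Si](C)(C)C(C)(C)C)c(OC)c2)c(OC)c1 | intermediate
19 | ABC trimer, ring C C3 to C5 methoxy, C6 TBS ether | COc1cc(OC)c(Oc2cc(OC)c(Oc3cc(OC)c(OC)c(OC)c3O[Si](C)(C)C(C)(C)C)c(OC)c2)c(OC)c1 | intermediate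
20 | ABC phenol, ring C C3 to C5 methoxy, C6 hydroxyl | COc1cc(OC)c(Oc2cc(OC)c(Oc3cc(OC)c(OC)c(OC)c3O)c(OC)c2)c(OC)c1 | intermediate
21 | ABCD benzyl ether: 20 bearing a 4-benzyloxy-3,5-dimethoxyphenyl group (ring D) on the ring C C6 oxygen | COc1cc(OC)c(Oc2cc(OC)c(Oc3cc(OC)c(OC)c(OC)c3Oc4cc(OC)c(OCc5ccccc5)c(OC)c4)c(OC)c2)c(OC)c1 | intermediate
22 | ABCD phenol (free hydroxyl at ring D C4) | COc1cc(OC)c(Oc2cc(OC)c(Oc3cc(OC)c(OC)c(OC)c3Oc4cc(OC)c(O)c(OC)c4)c(OC)c2)c(OC)c1 | intermediate
23 | ABCD (E)-1,2-dichlorovinyl ether (on the ring D C4 oxygen) | COc1cc(OC)c(Oc2cc(OC)c(Oc3cc(OC)c(OC)c(OC)c3Oc4cc(OC)c(O/C(Cl)=C\Cl)c(OC)c4)c(OC)c2)c(OC)c1 | intermediate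
24 | ABCD chloroethynyl ether | COc1cc(OC)c(Oc2cc(OC)c(Oc3cc(OC)c(OC)c(OC)c3Oc4cc(OC)c(OC#CCl)c(OC)c4)c(OC)c2)c(OC)c1 | intermediate
25 | ABCD lithium acetylide | COc1cc(OC)c(Oc2cc(OC)c(Oc3cc(OC)c(OC)c(OC)c3Oc4cc(OC)c(OC#C[Li])c(OC)c4)c(OC)c2)c(OC)c1 | intermediate
26 | ABCD ethynyl ether | COc1cc(OC)c(Oc2cc(OC)c(Oc3cc(OC)c(OC)c(OC)c3Oc4cc(OC)c(OC#C)c(OC)c4)c(OC)c2)c(OC)c1 | intermediate
27 | ABCD 1-iodovinyl ether | COc1cc(OC)c(Oc2cc(OC)c(Oc3cc(OC)c(OC)c(OC)c3Oc4cc(OC)c(OC(I)=C)c(OC)c4)c(OC)c2)c(OC)c1 | intermediate
28 | ABCD vinyllithium | COc1cc(OC)c(Oc2cc(OC)c(Oc3cc(OC)c(OC)c(OC)c3Oc4cc(OC)c(OC([Li])=C)c(OC)c4)c(OC)c2)c(OC)c1 | intermediate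
29 | ABCD lithium alkoxide (racemic 1,2-adduct to the squarate) | COc1cc(OC)c(Oc2cc(OC)c(Oc3cc(OC)c(OC)c(OC)c3Oc4cc(OC)c(OC(=C)C5(O[Li])C(OC)=C(OC)C5=O)c(OC)c4)c(OC)c2)c(OC)c1 | intermediate
30 | racemic 4-[1-(ABCD-oxy)vinyl]-4-(tert-butyldimethylsilyloxy)-2,3-dimethoxycyclobut-2-en-1-one | COc1cc(OC)c(Oc2cc(OC)c(Oc3cc(OC)c(OC)c(OC)c3Oc4cc(OC)c(OC(=C)C5(O[Si](C)(C)C(C)(C)C)C(OC)=C(OC)C5=O)c(OC)c4)c(OC)c2)c(OC)c1 | intermediate
31 | ABCD (Z)-dienylketene | COc1cc(OC)c(Oc2cc(OC)c(Oc3cc(OC)c(OC)c(OC)c3Oc4cc(OC)c(OC(=C)/C(O[Si](C)(C)C(C)(C)C)=C(OC)\C(OC)=C=O)c(OC)c4)c(OC)c2)c(OC)c1 | intermediate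
32 | ring E cyclohexa-2,4-dienone (keto tautomer of 33) | COc1cc(OC)c(Oc2cc(OC)c(Oc3cc(OC)c(OC)c(OC)c3Oc4cc(OC)c(OC5=C(O[Si](C)(C)C(C)(C)C)C(OC)=C(OC)C(=O)C5)c(OC)c4)c(OC)c2)c(OC)c1 | intermediate
33 | ABCDE pentamer, ring E C3 phenol, C4 and C5 methoxy, C6 TBS ether | COc1cc(OC)c(Oc2cc(OC)c(Oc3cc(OC)c(OC)c(OC)c3Oc4cc(OC)c(Oc5cc(O)c(OC)c(OC)c5O[Si](C)(C)C(C)(C)C)c(OC)c4)c(OC)c2)c(OC)c1 | intermediate
34 | ABCDE pentamer, ring E C3 to C5 methoxy, C6 TBS ether | COc1cc(OC)c(Oc2cc(OC)c(Oc3cc(OC)c(OC)c(OC)c3Oc4cc(OC)c(Oc5cc(OC)c(OC)c(OC)c5O[Si](C)(C)C(C)(C)C)c(OC)c4)c(OC)c2)c(OC)c1 | intermediate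
35 | ABCDE phenol, ring E C6 hydroxyl | COc1cc(OC)c(Oc2cc(OC)c(Oc3cc(OC)c(OC)c(OC)c3Oc4cc(OC)c(Oc5cc(OC)c(OC)c(OC)c5O)c(OC)c4)c(OC)c2)c(OC)c1 | intermediate
36 | 3,4,5-trimethoxyphenylboronic acid (ring G) | COc1cc(B(O)O)cc(OC)c1OC | starting material
37 | FG bromide: 5-bromo-1,3-dimethoxy-2-(3,4,5-trimethoxyphenoxy)benzene | COc1cc(Br)cc(OC)c1Oc2cc(OC)c(OC)c(OC)c2 | intermediate
38 | octadeca-O-methyl heptamer (all eighteen hydroxyls of the target as methyl ethers) | COc1cc(OC)c(Oc2cc(OC)c(Oc3cc(OC)c(OC)c(OC)c3Oc4cc(OC)c(Oc5cc(OC)c(OC)c(OC)c5Oc6cc(OC)c(Oc7cc(OC)c(OC)c(OC)c7)c(OC)c6)c(OC)c4)c(OC)c2)c(OC)c1 | intermediate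
39 | CNP0292517.0 (heptameric phenyl ether, eighteen free hydroxyls, achiral) | Oc1cc(O)c(Oc2cc(O)c(Oc3cc(O)c(O)c(O)c3Oc3cc(O)c(Oc4cc(O)c(O)c(O)c4Oc4cc(O)c(Oc5cc(O)c(O)c(O)c5)c(O)c4)c(O)c3)c(O)c2)c(O)c1 | target

Total step count: 20. Longest linear sequence: 19 (steps 1 to 17, then 19 and 20). Step 18 is a one-step branch.

Steps most likely to fail

Step 8, the ring expansion.
- What may go wrong: the ring opening may need a temperature at which the aryl vinyl ether or the silyl group does not last. The dienylketene may also be lost to dimerisation or to traces of water before it closes.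
- Fallback: this route gives up the electrocyclic construction of ring C. It sets out from AB phenol 5 and comes back at ABC phenol 20.
  - Commercial 5-bromo-1,2,3-trimethoxybenzene is formylated at its only kind of free position (Cl2CHOMe, TiCl4, Rieche formylation) to 2-bromo-4,5,6-trimethoxybenzaldehyde F1.
  - Ullmann coupling of 5 with this bromide (CuI, picolinic acid, K3PO4, DMSO), helped by the ortho formyl group, should give the ABC aldehyde F2.
  - Baeyer–Villiger oxidation with mCPBA turns the electron-rich aldehyde into the ABC aryl formate F3.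
  - K2CO3 in MeOH releases 20.

Step 6, the hydroiodination.
- What may go wrong: a second addition of HI, or hydrolysis of the iodo enol ether to the aryl acetate during handling, may erode the material before the exchange.
- Fallback: this route replaces hydrohalogenation by hydrometalation. It sets out from ethynyl ether 10 and comes back at vinyllithium 13 inside step 7.
  - Hydrostannylation with Bu3SnH under Pd(PPh3)4 catalysis, which on alkoxyalkynes places tin on the oxygen-bearing carbon, should give the AB 1-(tributylstannyl)vinyl ether F4.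
  - This stannane can be purified on amine-deactivated silica.
  - Tin–lithium exchange with n-BuLi in THF at −78 °C then generates 13 without t-BuLi.

Step 20, the eighteen-fold demethylation.
- What may go wrong: partly cleaved boron complexes may precipitate and stop the reaction short. The pyrogallol-type rings may oxidise in air during isolation of the free polyphenol.
- Fallback: this route isolates the product through a stable derivative. It sets out from 38 and comes back at 39.
  - After the BBr3 treatment the crude polyphenol is not purified but acetylated directly (Ac2O, pyridine) to the heptamer octadecaacetate F5.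
  - This acetate is air-stable and can be separated by chromatography from under-cleaved congeners.
  - Acid-catalysed methanolysis (HCl from AcCl in degassed MeOH, Ar) then frees 39 under non-basic conditions.

Further compounds
F1 | step 8 | 2-bromo-4,5,6-trimethoxybenzaldehyde | O=Cc1c(Br)cc(OC)c(OC)c1OC
F2 | step 8 | ABC aldehyde (formyl group at ring C C6) | COc1cc(OC)c(Oc2cc(OC)c(Oc3cc(OC)c(OC)c(OC)c3C=O)c(OC)c2)c(OC)c1
F3 | step 8 | ABC aryl formate (formyloxy group at ring C C6) | COc1cc(OC)c(Oc2cc(OC)c(Oc3cc(OC)c(OC)c(OC)c3OC=O)c(OC)c2)c(OC)c1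
F4 | step 6 | AB 1-(tributylstannyl)vinyl ether | COc1cc(OC)c(Oc2cc(OC)c(OC(=C)[Sn](CCCC)(CCCC)CCCC)c(OC)c2)c(OC)c1
F5 | step 20 | heptamer octadecaacetate | CC(=O)Oc1cc(OC(C)=O)c(Oc2cc(OC(C)=O)c(Oc3cc(OC(C)=O)c(OC(C)=O)c(OC(C)=O)c3Oc4cc(OC(C)=O)c(Oc5cc(OC(C)=O)c(OC(C)=O)c(OC(C)=O)c5Oc6cc(OC(C)=O)c(Oc7cc(OC(C)=O)c(OC(C)=O)c(OC(C)=O)c7)c(OC(C)=O)c6)c(OC(C)=O)c4)c(OC(C)=O)c2)c(OC(C)=O)c1
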